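**Plan**

- The chain is numbered from the aryl ketone carbon C1. After unmasking the two phenols, the retrosynthesis cuts C8–C9 and C9–C10 (allyl chloride + CO + isobutenylstannane), then C6=C7 (Wittig), then C1–aryl (aryllithium + aldehyde).
- The C1–C6 unit that remains has a quaternary C3 carrying two two-carbon arms, the vinyl group and C2–C1. With C1 as an enol ether, these arms are the two olefinic halves of a ring-opened 3-methyl-3-alkylcyclopropene whose sp3 ring carbon is C3; this feature makes the key step possible.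
- Forward: alkenol → silyl ether → dibromocyclopropane → bromocyclopropane → cyclopropene, then ring-opening cross-metathesis with butyl vinyl ether. The three-membered ring opens and no ring closes; the resorcinol ring is bought. The chain is then joined in the order C1–aryl, C6=C7, C8–C9–C10.
- The only stereocentre (C3, R in the target) is set in the metathesis, where a stereogenic-at-molybdenum alkylidene selects one of the two enantiotopic cyclopropene CH carbons. Being quaternary, it cannot epimerise later. The 6E olefin comes from a formyl-stabilised ylide.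

Key step: step 5

Assumption: the route is written for the enantiomer of the aryloxide ligand that delivers the (4S) metathesis product.

**Route**

Step 1
Reactants: 1 4-methylpent-4-en-1-ol
Product: 2 tert-butyldimethyl[(4-methylpent-4-en-1-yl)oxy]silane
Conditions: TBSCl (1.1 equiv), imidazole (2 equiv), CH2Cl2, 0 °C to rt
Reagents that add atoms: tert-butyldimethylsilyl chloride, CC(C)(C)[Si](C)(C)Cl
Why: Standard silylation of a primary alcohol gives an ether that should tolerate the carbene, Grignard, alkoxide and alkylidene reagents that follow.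

Step 2
Reactants: 2 tert-butyldimethyl[(4-methylpent-4-en-1-yl)oxy]silane; 3 bromoform
Product: 5 tert-butyl[3-(2,2-dibromo-1-methylcyclopropyl)propoxy]dimethylsilane (racemic), via dibromocarbene 4 (not isolated)
Conditions: CHBr3 (2 equiv), KOtBu (2.5 equiv), pentane, 0 °C to rt
Reagents that add atoms: none
Why: α-Elimination of HBr from bromoform gives dibromocarbene, which adds to the electron-rich 1,1-disubstituted alkene in a [2+1] cycloaddition; the ring stereocentre is racemic and is erased in step 4.

Step 3
Reactants: 5 tert-butyl[3-(2,2-dibromo-1-methylcyclopropyl)propoxy]dimethylsilane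
Product: 6 tert-butyl[3-(2-bromo-1-methylcyclopropyl)propoxy]dimethylsilane (racemic cis/trans mixture)
Conditions: EtMgBr (1.3 equiv), Ti(OiPr)4 (5 mol%), Et2O, rt
Reagents that add atoms: none
Why: Titanium-catalysed hydrodebromination of gem-dibromocyclopropanes with EtMgBr should stop at the monobromide, and both diastereomers are usable because each has a ring hydrogen available for the elimination in step 4.

Step 4
Reactants: 6 tert-butyl[3-(2-bromo-1-methylcyclopropyl)propoxy]dimethylsilane
Product: 7 tert-butyldimethyl[3-(1-methylcycloprop-2-en-1-yl)propoxy]silane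
Conditions: KOtBu (1.5 equiv), DMSO, 20 °C
Reagents that add atoms: none
Why: Base-induced 1,2-dehydrobromination is the standard entry to 3,3-disubstituted cyclopropenes, which have no allylic ring hydrogen and so cannot isomerise to methylenecyclopropanes; both stereocentres of 6 vanish to give an achiral alkene.

Step 5
Reactants: 7 tert-butyldimethyl[3-(1-methylcycloprop-2-en-1-yl)propoxy]silane; 8 butyl vinyl ether
Product: 9 {[(4S,5Z)-6-butoxy-4-ethenyl-4-methylhex-5-en-1-yl]oxy}(tert-butyl)dimethylsilane
Conditions: Mo(N-2,6-i-Pr2C6H3)(CHCMe2Ph)(2,5-Me2C4H2N)(OAr*) (3 mol%), formed in situ from Mo(N-2,6-i-Pr2C6H3)(CHCMe2Ph)(2,5-Me2C4H2N)2 and HOAr* = 3,3′-dibromo-2′-(tert-butyldimethylsilyloxy)-5,5′,6,6′,7,7′,8,8′-octahydro-1,1′-binaphthalen-2-ol (enantiomer chosen for the 4S configuration of 9); 8 (10 equiv), C6H6, 22 °C, N2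
Reagents that add atoms: none
Why: Initiation with the vinyl ether converts the neophylidene into Mo=CH(OBu), which adds [2+2] to the strained ring double bond of 7; cycloreversion of the molybdacyclobutane cleaves that bond, so one ring CH becomes the enol ether terminus and the other a new alkylidene, which a second vinyl ether molecule releases as the terminal vinyl group while regenerating Mo=CH(OBu). The closest known reaction type is the enantioselective ring-opening cross-metathesis of 3,3-disubstituted cyclopropenes with enol ethers by stereogenic-at-metal molybdenum monoaryloxide pyrrolide alkylidenes, documented chiefly for aryl/methyl cyclopropenes. No ring closes: the three-membered ring opens, and the vinyl C=C and the later C2=C1 bond end up on the same carbon. The only new stereocentre, C3, arises because the two olefinic CH carbons of 7 are enantiotopic; the stereogenic hexavalent molybdenum centre with its bulky enantiopure aryloxide decides which of them binds the metal, with the cyclopropene expected to approach by its methyl-bearing face. The step needs three selectivities: enantiotopic-carbon selection is imposed by the catalyst; methyl-versus-alkyl face selection rests only on the size difference between CH3 and the silyloxypropyl chain and is the weak point; cross- over homo-metathesis is secured by ring strain, excess vinyl ether and the inertness of the neopentyl-type vinyl and enol ether groups of 9. The Z geometry expected for the enol ether is of no consequence because step 6 hydrolyses it.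

Step 6
Reactants: 9 {[(4S,5Z)-6-butoxy-4-ethenyl-4-methylhex-5-en-1-yl]oxy}(tert-butyl)dimethylsilane
Product: 10 (3R)-6-[(tert-butyldimethylsilyl)oxy]-3-ethenyl-3-methylhexanal
Conditions: oxalic acid dihydrate (cat.), THF/H2O 4:1, 20 °C
Reagents that add atoms: water, O
Why: Acid-catalysed enol ether hydrolysis should proceed under conditions much milder than those that cleave a primary TBS ether; no bond to C3 is touched, and the descriptor changes from 4S to 3R only because the CIP ranking of the arms changes.

Step 7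
Reactants: 11 4-bromoresorcinol
Product: 12 1-bromo-2,4-bis(methoxymethoxy)benzene
Conditions: MOMCl (2.5 equiv), i-Pr2NEt (3 equiv), CH2Cl2, 0 °C to rt
Reagents that add atoms: chloromethyl methyl ether, COCCl
Why: O-Alkylation of both phenols gives acetal ethers that tolerate, and through chelation assist, the bromine–lithium exchange of step 8.

Step 8
Reactants: 12 1-bromo-2,4-bis(methoxymethoxy)benzene; 10 (3R)-6-[(tert-butyldimethylsilyl)oxy]-3-ethenyl-3-methylhexanal
Product: 14 (3R)-1-[2,4-bis(methoxymethoxy)phenyl]-6-[(tert-butyldimethylsilyl)oxy]-3-ethenyl-3-methylhexan-1-ol (both C1 epimers), via aryllithium 13 (not isolated)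
Conditions: 12 (1.2 equiv), n-BuLi (1.15 equiv), THF, −78 °C; then 10, −78 °C; then H2O
Reagents that add atoms: n-butyllithium, [Li]CCCC (supplies only the lithium of intermediate 13)
Why: Bromine–lithium exchange followed by 1,2-addition of the aryllithium to the aldehyde forms the C1–aryl bond; the carbinol centre forms as a mixture that step 10 removes.

Step 9
Reactants: 14 (3R)-1-[2,4-bis(methoxymethoxy)phenyl]-6-[(tert-butyldimethylsilyl)oxy]-3-ethenyl-3-methylhexan-1-ol
Product: 15 (3R)-1-[2,4-bis(methoxymethoxy)phenyl]-3-ethenyl-3-methylhexane-1,6-diol (both C1 epimers)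
Conditions: TBAF (1.2 equiv), THF, 0 °C to rt
Reagents that add atoms: none
Why: Fluoride-induced Si–O cleavage under basic conditions spares the MOM acetals and the acid-labile electron-rich benzylic alcohol.

Step 10
Reactants: 15 (3R)-1-[2,4-bis(methoxymethoxy)phenyl]-3-ethenyl-3-methylhexane-1,6-diol
Product: 16 (4R)-6-[2,4-bis(methoxymethoxy)phenyl]-4-ethenyl-4-methyl-6-oxohexanal
Conditions: Dess–Martin periodinane (2.6 equiv), CH2Cl2, 0 °C to rt
Reagents that add atoms: none
Why: Dess–Martin oxidation should convert the benzylic and the primary alcohol in one operation under non-basic conditions, which keeps the resulting 1,6-keto aldehyde from intramolecular aldol closure.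

Step 11
Reactants: 16 (4R)-6-[2,4-bis(methoxymethoxy)phenyl]-4-ethenyl-4-methyl-6-oxohexanal; 17 2-(triphenylphosphoranylidene)propanal
Product: 18 (2E,6R)-8-[2,4-bis(methoxymethoxy)phenyl]-6-ethenyl-2,6-dimethyl-8-oxooct-2-enal
Conditions: 17 (1.3 equiv), toluene, 80 °C
Reagents that add atoms: none
Why: Wittig olefination with a formyl-stabilised ylide should give the (E)-trisubstituted enal and react only with the aldehyde, leaving the hindered electron-rich aryl ketone untouched.

Step 12
Reactants: 18 (2E,6R)-8-[2,4-bis(methoxymethoxy)phenyl]-6-ethenyl-2,6-dimethyl-8-oxooct-2-enal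
Product: 19 (3R,6E)-1-[2,4-bis(methoxymethoxy)phenyl]-3-ethenyl-8-hydroxy-3,7-dimethyloct-6-en-1-one
Conditions: NaBH4 (1 equiv), MeOH/THF, −40 °C
Reagents that add atoms: none
Why: Hydride 1,2-reduction of an enal is much faster than reduction of the deactivated dialkoxyaryl ketone next to a neopentyl-type methylene, so only the aldehyde should be reduced at low temperature.

Step 13
Reactants: 19 (3R,6E)-1-[2,4-bis(methoxymethoxy)phenyl]-3-ethenyl-8-hydroxy-3,7-dimethyloct-6-en-1-one
Product: 21 (3R,6E)-1-[2,4-bis(methoxymethoxy)phenyl]-8-chloro-3-ethenyl-3,7-dimethyloct-6-en-1-one, via allylic mesylate 20 (not isolated)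
Conditions: MsCl (1.3 equiv), 2,4,6-collidine (2 equiv), LiCl (3 equiv), DMF, 0 °C
Reagents that add atoms: methanesulfonyl chloride, CS(=O)(=O)Cl (mesyl group of intermediate 20 only); lithium chloride, [Li+].[Cl-]
Why: Mesylation with in situ SN2 displacement by chloride (Collington–Meyers procedure) converts primary allylic alcohols into chlorides without allylic transposition or loss of E geometry.

Step 14
Reactants: 22 (2-methylprop-1-en-1-yl)magnesium bromide
Product: 23 tributyl(2-methylprop-1-en-1-yl)stannane
Conditions: Bu3SnCl (0.9 equiv), THF, 0 °C to rt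
Reagents that add atoms: tributyltin chloride, CCCC[Sn](Cl)(CCCC)CCCC
Why: Transmetalation of an alkenylmagnesium halide onto a trialkyltin chloride is the standard preparation of alkenylstannanes.

Step 15
Reactants: 21 (3R,6E)-1-[2,4-bis(methoxymethoxy)phenyl]-8-chloro-3-ethenyl-3,7-dimethyloct-6-en-1-one; 23 tributyl(2-methylprop-1-en-1-yl)stannane
Product: 24 (3R,6E)-1-[2,4-bis(methoxymethoxy)phenyl]-3-ethenyl-3,7,11-trimethyldodeca-6,10-diene-1,9-dione
Conditions: Pd2(dba)3 (2.5 mol%), PPh3 (10 mol%), CO (3 atm), THF, 50 °C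
Reagents that add atoms: carbon monoxide, [C-]#[O+]
Why: In this carbonylative Stille coupling the allyl chloride adds oxidatively to zerovalent palladium, CO inserts at the primary allyl terminus, and transmetalation from tin with reductive elimination gives the allyl alkenyl ketone with the E olefin retained, under neutral conditions that tolerate the aryl ketone.

Step 16
Reactants: 24 (3R,6E)-1-[2,4-bis(methoxymethoxy)phenyl]-3-ethenyl-3,7,11-trimethyldodeca-6,10-diene-1,9-dione
Product: 26 (3R,6E)-1-(2,4-dihydroxyphenyl)-3-ethenyl-3,7,11-trimethyldodeca-6,10-diene-1,9-dione, via bis-TMS aryl ether 25 (not isolated)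
Conditions: TMSOTf (4 equiv), 2,2′-bipyridyl (6 equiv), MeCN, 0 °C to rt; then H2O
Reagents that add atoms: trimethylsilyl trifluoromethanesulfonate, C[Si](C)(C)OS(=O)(=O)C(F)(F)F (silyl groups of intermediate 25 only)
Why: Silyl triflate/2,2′-bipyridyl cleavage of aromatic MOM ethers passes through the aryl silyl ethers, which water hydrolyses, so the bipyridyl-buffered medium should contain no acid or base strong enough to move the C6=C7 bond into conjugation with the C9 ketone.

**Compound list**

1 | 4-methylpent-4-en-1-ol | C=C(C)CCCO | starting material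
2 | tert-butyldimethyl[(4-methylpent-4-en-1-yl)oxy]silane | C=C(C)CCCO[Si](C)(C)C(C)(C)C | intermediate
3 | bromoform (tribromomethane) | BrC(Br)Br | starting material
4 | dibromocarbene (not isolated) | Br[C]Br | intermediate
5 | tert-butyl[3-(2,2-dibromo-1-methylcyclopropyl)propoxy]dimethylsilane (racemic) | CC1(CCCO[Si](C)(C)C(C)(C)C)CC1(Br)Br | intermediate
6 | tert-butyl[3-(2-bromo-1-methylcyclopropyl)propoxy]dimethylsilane (racemic, cis/trans mixture) | CC1(CCCO[Si](C)(C)C(C)(C)C)CC1Br | intermediate
7 | tert-butyldimethyl[3-(1-methylcycloprop-2-en-1-yl)propoxy]silane (achiral) | CC1(CCCO[Si](C)(C)C(C)(C)C)C=C1 | intermediate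
8 | butyl vinyl ether | C=COCCCC | starting material
9 | {[(4S,5Z)-6-butoxy-4-ethenyl-4-methylhex-5-en-1-yl]oxy}(tert-butyl)dimethylsilane | C=C[C@](C)(CCCO[Si](C)(C)C(C)(C)C)/C=C\OCCCC | intermediate
10 | (3R)-6-[(tert-butyldimethylsilyl)oxy]-3-ethenyl-3-methylhexanal | C=C[C@](C)(CCCO[Si](C)(C)C(C)(C)C)CC=O | intermediate
11 | 4-bromoresorcinol (4-bromobenzene-1,3-diol) | Oc1ccc(Br)c(O)c1 | starting material
12 | 1-bromo-2,4-bis(methoxymethoxy)benzene | COCOc1ccc(Br)c(OCOC)c1 | intermediate
13 | [2,4-bis(methoxymethoxy)phenyl]lithium (not isolated) | [Li]c1ccc(OCOC)cc1OCOC | intermediate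
14 | (3R)-1-[2,4-bis(methoxymethoxy)phenyl]-6-[(tert-butyldimethylsilyl)oxy]-3-ethenyl-3-methylhexan-1-ol (both C1 epimers) | C=C[C@](C)(CCCO[Si](C)(C)C(C)(C)C)CC(O)c1ccc(OCOC)cc1OCOC | intermediate
15 | (3R)-1-[2,4-bis(methoxymethoxy)phenyl]-3-ethenyl-3-methylhexane-1,6-diol (both C1 epimers) | C=C[C@](C)(CCCO)CC(O)c1ccc(OCOC)cc1OCOC | intermediate
16 | (4R)-6-[2,4-bis(methoxymethoxy)phenyl]-4-ethenyl-4-methyl-6-oxohexanal | C=C[C@](C)(CCC=O)CC(=O)c1ccc(OCOC)cc1OCOC | intermediate
17 | 2-(triphenylphosphoranylidene)propanal | CC(C=O)=P(c1ccccc1)(c1ccccc1)c1ccccc1 | starting material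
18 | (2E,6R)-8-[2,4-bis(methoxymethoxy)phenyl]-6-ethenyl-2,6-dimethyl-8-oxooct-2-enal | C=C[C@](C)(CC/C=C(\C)C=O)CC(=O)c1ccc(OCOC)cc1OCOC | intermediate
19 | (3R,6E)-1-[2,4-bis(methoxymethoxy)phenyl]-3-ethenyl-8-hydroxy-3,7-dimethyloct-6-en-1-one | C=C[C@](C)(CC/C=C(\C)CO)CC(=O)c1ccc(OCOC)cc1OCOC | intermediate
20 | (2E,6R)-8-[2,4-bis(methoxymethoxy)phenyl]-6-ethenyl-2,6-dimethyl-8-oxooct-2-en-1-yl methanesulfonate (not isolated) | C=C[C@](C)(CC/C=C(\C)COS(C)(=O)=O)CC(=O)c1ccc(OCOC)cc1OCOC | intermediate
21 | (3R,6E)-1-[2,4-bis(methoxymethoxy)phenyl]-8-chloro-3-ethenyl-3,7-dimethyloct-6-en-1-one | C=C[C@](C)(CC/C=C(\C)CCl)CC(=O)c1ccc(OCOC)cc1OCOC | intermediate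
22 | (2-methylprop-1-en-1-yl)magnesium bromide | CC(C)=C[Mg]Br | starting material
23 | tributyl(2-methylprop-1-en-1-yl)stannane | CCCC[Sn](CCCC)(CCCC)C=C(C)C | intermediate
24 | (3R,6E)-1-[2,4-bis(methoxymethoxy)phenyl]-3-ethenyl-3,7,11-trimethyldodeca-6,10-diene-1,9-dione | C=C[C@](C)(CC/C=C(\C)CC(=O)C=C(C)C)CC(=O)c1ccc(OCOC)cc1OCOC | intermediate
25 | (3R,6E)-1-{2,4-bis[(trimethylsilyl)oxy]phenyl}-3-ethenyl-3,7,11-trimethyldodeca-6,10-diene-1,9-dione (not isolated) | C=C[C@](C)(CC/C=C(\C)CC(=O)C=C(C)C)CC(=O)c1ccc(O[Si](C)(C)C)cc1O[Si](C)(C)C | intermediate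
26 | (3R,6E)-1-(2,4-dihydroxyphenyl)-3-ethenyl-3,7,11-trimethyldodeca-6,10-diene-1,9-dione (CNP0208188.1) | C=C[C@](C)(CC/C=C(\C)CC(=O)C=C(C)C)CC(=O)c1ccc(O)cc1O | target

**Summary**

Total step count: 16. Longest linear sequence: 14 steps (steps 1–6, 8–13, 15, 16); steps 7 and 14 are one-step side branches.

**Steps most likely to fail**

1. Step 5. The catalyst may not distinguish the methyl face from the silyloxypropyl face of the cyclopropene well enough, which would erode the enantiomeric purity at C3; ring-opening oligomerisation of 7 could also compete with cross-metathesis.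
Fallback (auxiliary-controlled conjugate vinylation; leaves the route at 2 and rejoins at 10): ozonolysis of 2 (O3, CH2Cl2, −78 °C; Me2S) should give 5-[(tert-butyldimethylsilyl)oxy]pentan-2-one F1. Horner–Wadsworth–Emmons olefination with triethyl phosphonoacetate and NaH in THF, with removal of the Z isomer, would give ethyl (2E)-6-[(tert-butyldimethylsilyl)oxy]-3-methylhex-2-enoate F2. Hydrolysis with LiOH would give (2E)-6-[(tert-butyldimethylsilyl)oxy]-3-methylhex-2-enoic acid F3. Its pivaloyl mixed anhydride (PivCl, Et3N) would be coupled with (4S)-4-phenyl-1,3-oxazolidin-2-one and LiCl to give (4S)-3-{(2E)-6-[(tert-butyldimethylsilyl)oxy]-3-methylhex-2-enoyl}-4-phenyl-1,3-oxazolidin-2-one F4. Vinylmagnesium bromide with CuBr·SMe2 (THF, −78 to −20 °C) should add to the magnesium-chelated s-cis imide from the face opposite the phenyl group, giving (4S)-3-{(3R)-6-[(tert-butyldimethylsilyl)oxy]-3-ethenyl-3-methylhexanoyl}-4-phenyl-1,3-oxazolidin-2-one F5. LiBH4 would release the auxiliary and give (3R)-6-[(tert-butyldimethylsilyl)oxy]-3-ethenyl-3-methylhexan-1-ol F6, which Dess–Martin oxidation would convert into 10.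

2. Step 15. Direct allyl–alkenyl coupling without CO uptake, slow tin-to-palladium transfer of the β,β-disubstituted alkenyl group, or migration of the C6=C7 bond into conjugation during the reaction could each reduce the outcome.
Fallback (alkyne coupling and 1,3-oxygen shift in place of carbonylation; leaves the route at 21 and rejoins at 24): 21 would be coupled with 2-methylbut-3-yn-2-ol (CuI, K2CO3, NaI, DMF, 20 °C) to give the skipped enyne carbinol (3R,6E)-1-[2,4-bis(methoxymethoxy)phenyl]-3-ethenyl-11-hydroxy-3,7,11-trimethyldodec-6-en-9-yn-1-one F7. A Meyer–Schuster rearrangement (AuCl(PPh3), AgOTf and MoO2(acac)2, each about 1 mol%, toluene, 20 °C) would then move the oxygen from C11 to C9 and give enone 24.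

3. Step 16. The C6=C7 bond could migrate into conjugation with the C9 ketone, C8 could undergo silylative enolisation, or cleavage of the para acetal could stall.
Fallback (phenols unmasked before the sensitive dienone exists; leaves the route at 18 and ends at 26): 18 would be deprotected with HCl in MeOH at 40 °C, followed by aqueous work-up, to give (2E,6R)-8-(2,4-dihydroxyphenyl)-6-ethenyl-2,6-dimethyl-8-oxooct-2-enal F8. NaBH4 in MeOH at −40 °C would give (3R,6E)-1-(2,4-dihydroxyphenyl)-3-ethenyl-8-hydroxy-3,7-dimethyloct-6-en-1-one F9. PPh3 with hexachloroacetone, which should leave the phenols alone, would give (3R,6E)-8-chloro-1-(2,4-dihydroxyphenyl)-3-ethenyl-3,7-dimethyloct-6-en-1-one F10. Carbonylative coupling of F10 with 23 under the conditions of step 15 would give 26 directly.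

**Further compounds**

F1 | step 5 | 5-[(tert-butyldimethylsilyl)oxy]pentan-2-one | CC(=O)CCCO[Si](C)(C)C(C)(C)C
F2 | step 5 | ethyl (2E)-6-[(tert-butyldimethylsilyl)oxy]-3-methylhex-2-enoate | CCOC(=O)/C=C(\C)CCCO[Si](C)(C)C(C)(C)C
F3 | step 5 | (2E)-6-[(tert-butyldimethylsilyl)oxy]-3-methylhex-2-enoic acid | OC(=O)/C=C(\C)CCCO[Si](C)(C)C(C)(C)C
F4 | step 5 | (4S)-3-{(2E)-6-[(tert-butyldimethylsilyl)oxy]-3-methylhex-2-enoyl}-4-phenyl-1,3-oxazolidin-2-one | O=C(/C=C(\C)CCCO[Si](C)(C)C(C)(C)C)N1C(=O)OC[C@@H]1c1ccccc1
F5 | step 5 | (4S)-3-{(3R)-6-[(tert-butyldimethylsilyl)oxy]-3-ethenyl-3-methylhexanoyl}-4-phenyl-1,3-oxazolidin-2-one | C=C[C@](C)(CCCO[Si](C)(C)C(C)(C)C)CC(=O)N1C(=O)OC[C@@H]1c1ccccc1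
F6 | step 5 | (3R)-6-[(tert-butyldimethylsilyl)oxy]-3-ethenyl-3-methylhexan-1-ol | C=C[C@](C)(CCCO[Si](C)(C)C(C)(C)C)CCO
F7 | step 15 | (3R,6E)-1-[2,4-bis(methoxymethoxy)phenyl]-3-ethenyl-11-hydroxy-3,7,11-trimethyldodec-6-en-9-yn-1-one | C=C[C@](C)(CC/C=C(\C)CC#CC(C)(C)O)CC(=O)c1ccc(OCOC)cc1OCOC
F8 | step 16 | (2E,6R)-8-(2,4-dihydroxyphenyl)-6-ethenyl-2,6-dimethyl-8-oxooct-2-enal | C=C[C@](C)(CC/C=C(\C)C=O)CC(=O)c1ccc(O)cc1O
F9 | step 16 | (3R,6E)-1-(2,4-dihydroxyphenyl)-3-ethenyl-8-hydroxy-3,7-dimethyloct-6-en-1-one | C=C[C@](C)(CC/C=C(\C)CO)CC(=O)c1ccc(O)cc1O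
F10 | step 16 | (3R,6E)-8-chloro-1-(2,4-dihydroxyphenyl)-3-ethenyl-3,7-dimethyloct-6-en-1-one | C=C[C@](C)(CC/C=C(\C)CCl)CC(=O)c1ccc(O)cc1O
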